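**Retrosynthetic overview**
1. Target ⇒ MOM-protected flavanone 13 by one final acidic deprotection.
2. C2–aryl bond of 13 ⇒ Pd(II)/PyOx-catalysed enantioselective conjugate addition of arylboronic acid 10 to chromone 12; this sets the only stereocentre (2S).
3. Chromone 12 ⇒ 5,7-dihydroxychromone, bought with the A/C rings intact; only the 7-OH is protected.
4. Boronic acid 10 ⇒ bromochromenol 6 (MOM protection, Li–Br exchange/borylation); the dimethylpyran ring of 6 ⇒ aryl 1,1-dimethylpropargyl ether Claisen/6π cascade.
5. Catechol oxygen pattern ⇒ Baeyer–Villiger of 5-bromosalicylaldehyde ether (fixes ether O para to Br). Ring order: B-ring pyran first, chromanone C-ring saturated last.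

Assumption 1: 5,7-dihydroxy-4H-chromen-4-one is treated as a catalogue starting material.
Assumption 2: the sense of induction is assigned by analogy with 3-methylcyclohexenone, where (S)-t-BuPyOx gives the (R)-adduct; on that basis (R)-t-BuPyOx is used for the (2S)-flavanone. This is from memory and by analogy, so confirm by CD and swap the ligand enantiomer if the sense is opposite.

**Step 1**
Reactants: 1, 5-bromo-2-hydroxybenzaldehyde; 2, 3-chloro-3-methylbut-1-yne
Product: 3, 5-bromo-2-[(2-methylbut-3-yn-2-yl)oxy]benzaldehyde
Conditions: DBU, CuCl2·2H2O (1 mol %), MeCN, 0 °C → rt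
Reagents that add atoms: 3-chloro-3-methylbut-1-yne (2), C#CC(C)(C)Cl
Why: Cu-catalysed propargylic O-alkylation (via a Cu-allenylidene) of the acidic phenoxide gives the tertiary aryl propargyl ether; the aldehyde is untouched.

**Step 2**
Reactants: 3; 4, m-chloroperoxybenzoic acid (mCPBA)
Product: 5, 5-bromo-2-[(2-methylbut-3-yn-2-yl)oxy]phenol
Conditions: mCPBA, NaHCO3, CH2Cl2, rt; then K2CO3, MeOH, rt
Reagents that add atoms: mCPBA (4), OOC(=O)c1cccc(Cl)c1 (one O inserted)
Why: Baeyer–Villiger (Dakin-type) oxidation, with the o-alkoxyaryl group migrating to give the aryl formate, which is methanolysed to the phenol; the alkyne and ArBr are inert and the buffer protects the tertiary ether.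

**Step 3**
Reactants: 5
Product: 6, 6-bromo-2,2-dimethyl-2H-chromen-8-ol
Conditions: PhNEt2, 185 °C, N2
Reagents that add atoms: none
Why: Aryl propargyl ether Claisen rearrangement to the only free ortho carbon, then 1,5-H shift and oxa-6π electrocyclisation, gives the 2,2-dimethylchromene with Br para to the ring oxygen.

**Step 4**
Reactants: 6; 7, chloromethyl methyl ether (MOMCl)
Product: 8, 6-bromo-8-(methoxymethoxy)-2,2-dimethyl-2H-chromene
Conditions: MOMCl, i-Pr2NEt, CH2Cl2, 0 °C → rt
Reagents that add atoms: MOMCl (7), COCCl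
Why: Standard phenol O-alkylation (acetal protection), needed so the phenol survives organolithium and Pd(II) chemistry.

**Step 5**
Reactants: 8; 9, triisopropyl borate
Product: 10, [8-(methoxymethoxy)-2,2-dimethyl-2H-chromen-6-yl]boronic acid
Conditions: n-BuLi, THF, −78 °C; B(Oi-Pr)3, −78 °C → rt; sat. aq NH4Cl
Reagents that add atoms: triisopropyl borate (9), CC(C)OB(OC(C)C)OC(C)C; water, O (workup hydrolysis, not numbered)
Why: Li–Br exchange is faster than any addition to the chromene alkene at −78 °C; borate trapping and mild hydrolysis give the boronic acid with the MOM ether intact.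

**Step 6**
Reactants: 11, 5,7-dihydroxy-4H-chromen-4-one; 7, MOMCl
Product: 12, 5-hydroxy-7-(methoxymethoxy)-4H-chromen-4-one
Conditions: MOMCl (1.1 equiv), K2CO3, acetone, rt
Reagents that add atoms: MOMCl (7), COCCl
Why: Selective O-alkylation of the acidic 7-OH; the 5-OH is hydrogen-bonded to the C4 carbonyl and stays free.

**Step 7**
Reactants: 12; 10 (2 equiv)
Product: 13, (2S)-5-hydroxy-7-(methoxymethoxy)-2-[8-(methoxymethoxy)-2,2-dimethyl-2H-chromen-6-yl]-2,3-dihydro-4H-chromen-4-one
Conditions: Pd(OCOCF3)2 (10 mol %), (R)-t-BuPyOx (12 mol %), NH4PF6 (30 mol %), H2O (5 equiv), ClCH2CH2Cl, 60 °C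
Reagents that add atoms: none (both fragments are the listed reactants; the C3–H comes from water)
Why: Pd(II)-catalysed asymmetric conjugate addition: transmetalation, enantiofacial migratory insertion of the chromone C2=C3 into Ar–Pd, then protonolysis of the Pd enolate, which also prevents ring opening; the ligand's t-Bu group controls the face and sets C2 as S (Assumption 2).

**Step 8**
Reactants: 13
Product: 14, (2S)-5,7-dihydroxy-2-(8-hydroxy-2,2-dimethyl-2H-chromen-6-yl)-2,3-dihydro-4H-chromen-4-one (target)
Conditions: 3 M aq HCl, MeOH, 45 °C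
Reagents that add atoms: none
Why: Acid-catalysed acetal (MOM) methanolysis frees both phenols; avoiding base prevents retro-oxa-Michael opening to the chalcone, so C2 is not scrambled, and the chromene alkene tolerates dilute acid.

**Compound list**
1 | 5-bromo-2-hydroxybenzaldehyde | O=Cc1cc(Br)ccc1O | starting material
2 | 3-chloro-3-methylbut-1-yne | C#CC(C)(C)Cl | starting material (reagent)
3 | 5-bromo-2-[(2-methylbut-3-yn-2-yl)oxy]benzaldehyde | O=Cc1cc(Br)ccc1OC(C)(C)C#C | intermediate
4 | m-chloroperoxybenzoic acid | OOC(=O)c1cccc(Cl)c1 | starting material (reagent)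
5 | 5-bromo-2-[(2-methylbut-3-yn-2-yl)oxy]phenol | Oc1cc(Br)ccc1OC(C)(C)C#C | intermediate
6 | 6-bromo-2,2-dimethyl-2H-chromen-8-ol | CC1(C)C=Cc2cc(Br)cc(O)c2O1 | intermediate
7 | chloromethyl methyl ether | COCCl | starting material (reagent)
8 | 6-bromo-8-(methoxymethoxy)-2,2-dimethyl-2H-chromene | CC1(C)C=Cc2cc(Br)cc(OCOC)c2O1 | intermediate
9 | triisopropyl borate | CC(C)OB(OC(C)C)OC(C)C | starting material (reagent)
10 | [8-(methoxymethoxy)-2,2-dimethyl-2H-chromen-6-yl]boronic acid | CC1(C)C=Cc2cc(B(O)O)cc(OCOC)c2O1 | intermediate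
11 | 5,7-dihydroxy-4H-chromen-4-one | O=c1ccoc2cc(O)cc(O)c12 | starting material
12 | 5-hydroxy-7-(methoxymethoxy)-4H-chromen-4-one | COCOc1cc(O)c2c(c1)occc2=O | intermediate
13 | (2S)-5-hydroxy-7-(methoxymethoxy)-2-[8-(methoxymethoxy)-2,2-dimethyl-2H-chromen-6-yl]chroman-4-one | CC1(C)C=Cc2cc([C@@H]3CC(=O)c4c(O)cc(OCOC)cc4O3)cc(OCOC)c2O1 | intermediate
14 | (2S)-5,7-dihydroxy-2-(8-hydroxy-2,2-dimethyl-2H-chromen-6-yl)chroman-4-one | CC1(C)C=Cc2cc([C@@H]3CC(=O)c4c(O)cc(O)cc4O3)cc(O)c2O1 | target

**Step count**
Total steps: 8. Longest linear sequence: 7 (steps 1–5, 7, 8); step 6 is a one-step side branch.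

**Three steps most likely to fail, with fallbacks**
1. Step 7. Risks are a sluggish electron-rich chromone, Pd chelation by the free 5-OH, protodeboronation of the electron-rich boronic acid and modest ee. Fallback: drop the C2–aryl disconnection and use the chalcone route.
   - Convert 8 to the 6-carbaldehyde (Li–Br exchange, DMF).
   - Claisen–Schmidt condensation with 2-hydroxy-4,6-bis(methoxymethoxy)acetophenone, then NaOAc cyclisation to the racemic flavanone.
   - Kinetic resolution by Rh/TsDPEN asymmetric transfer hydrogenation, recovering the (2S)-flavanone, then step 8.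
2. Step 2. Risks are over-oxidation to the benzoic acid and acid loss of the tertiary propargyl ether. Fallback: source the catechol oxygen from 4-bromo-2-methoxyphenol instead (propargylation, Claisen to 6-bromo-8-methoxy-2,2-dimethylchromene, NaSEt/DMF O-demethylation to 6), removing the oxidation altogether.
3. Step 8. Risks are acid-promoted MeOH addition to the chromene alkene and partial racemisation. Fallback: change the protecting-group strategy to TBS ethers at steps 4 and 6, removed at the end with buffered fluoride (HF·pyridine or TBAF/AcOH) under non-acidic, non-basic conditions.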